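Ring A is numbered C1(=O), C2(allyl), C3, C4(OMe), C5(OMe), C6, and the side chain C7H(CH3)–C8H2–aryl. The plan rests on disconnecting C4–C5 and C2–C3. One [4+2] cycloaddition of a ketene-acetal silyloxydiene with a lactate-derived 5-methylene-1,3-dioxolan-4-one closes ring A and sets the oxygenated quaternary C4. It exploits the C4(O)–C5(OMe)=C6–C1(=O) array, in which C4 sits beside the enol-ether carbon of a vinylogous ester. The precursors are the push–pull diene 9 and the tert-butyl acetal 5, whose lactone carbon becomes C7. C7 is then elaborated by ketone synthesis, enol triflate methylation and catalyst-controlled hydrogenation; C2 allylation, C2–C3 desaturation and desilylation finish the route.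

Key step: step 5

Remark: atom labels C1–C8 follow the target numbering above, while locants inside compound names follow each compound's own nomenclature; (R)-lactic acid is the enantiomer required, since it gives the (R)-dienophile and, by addition anti to tert-butyl, the 4S configuration.

Step 1
Reactants: 1 (R)-lactic acid; 2 pivalaldehyde
Product: 3 (2R,5R)-2-tert-butyl-5-methyl-1,3-dioxolan-4-one
Conditions: TsOH·H2O (cat.), pentane, reflux, azeotropic removal of water; cis isomer crystallised from pentane, −78 °C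
Reagents that add atoms: none
Why: Acid-catalysed acetalisation with removal of water closes the dioxolanone without touching the lactic acid stereocentre, and the cis (2R,5R) acetal, favoured at equilibrium and on crystallisation, is taken on.

Step 2
Reactants: 3 (2R,5R)-2-tert-butyl-5-methyl-1,3-dioxolan-4-one
Product: 5 (R)-2-tert-butyl-5-methylene-1,3-dioxolan-4-one, via bromo acetal 4 (not isolated)
Conditions: NBS, AIBN (cat.), CCl4, reflux; filter; Et3N, 0 °C → rt; distil
Reagents that add atoms: none
Why: Radical bromination (Wohl–Ziegler type) at the captodative C5–H followed by E2 dehydrobromination with the amine gives the exocyclic alkene, while the acetal carbon, which now carries all the chirality, is untouched.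

Step 3
Reactants: 6 1,1-dimethoxyethene; 7 acetyl chloride
Product: 8 4,4-dimethoxybut-3-en-2-one
Conditions: Et3N, Et2O, 0 °C → rt
Reagents that add atoms: none
Why: C-Acylation of the nucleophilic ketene acetal by the acid chloride (addition–elimination), with the amine taking up HCl, should give the push–pull enone.

Step 4
Reactants: 8 4,4-dimethoxybut-3-en-2-one
Product: 9 1,1-dimethoxy-3-(trimethylsilyloxy)buta-1,3-diene
Conditions: LiN(iPr)2, THF, −78 °C; Me3SiCl, −78 °C → rt; distil, use at once
Reagents that add atoms: chlorotrimethylsilane, C[Si](C)(C)Cl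
Why: Kinetic deprotonation of the methyl ketone and O-silylation of the enolate (silyl enol ether formation) should give the 3-silyloxydiene.

Step 5
Reactants: 5 (R)-2-tert-butyl-5-methylene-1,3-dioxolan-4-one; 9 1,1-dimethoxy-3-(trimethylsilyloxy)buta-1,3-diene
Product: 11 (2R,5S)-2-tert-butyl-6-methoxy-1,3-dioxaspiro[4.5]dec-6-ene-4,8-dione, via primary cycloadduct 10 (not isolated)
Conditions: toluene, BHT (cat.), 25 → 60 °C; then 0.05 M HCl, THF, 0 °C, 15 min
Reagents that add atoms: none
Why: A normal-electron-demand, strongly asynchronous Diels–Alder cycloaddition joins the nucleophilic CH2 terminus of 9 to the exocyclic methylene of 5 (C2–C3) and the ketene-acetal carbon to the captodative α-carbon (C4–C5), after which mild acid cleaves the silyl enol ether and eliminates one methanol from the ketal to leave the vinylogous ester. The closest known reactions are cycloadditions of 1,1-dialkoxy-3-silyloxybutadienes, which give 3-alkoxycyclohexenones, and of 2-tert-butyl-5-methylene-1,3-dioxolan-4-ones used as chiral α-oxyacrylates. Ring A closes by intermolecular [4+2] cycloaddition, both σ-bonds forming suprafacially in one event to give a six-membered carbocycle spiro-fused at the former C5 of the dioxolanone. The one new stereocentre, C4, is controlled by the acetal carbon: tert-butyl shields one face of the planar dienophile and the diene should add anti to it, giving 5S in 11, which is 4S in the target. Regiochemistry is secured by matched polarisation (largest HOMO coefficient at the diene CH2, largest LUMO coefficient at the dienophile CH2), and endo/exo selectivity is irrelevant because the ketal carbon becomes sp2 on work-up.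

Step 6
Reactants: 11 (2R,5S)-2-tert-butyl-6-methoxy-1,3-dioxaspiro[4.5]dec-6-ene-4,8-dione
Product: 12 (1S)-1-hydroxy-N,2-dimethoxy-N-methyl-4-oxocyclohex-2-ene-1-carboxamide
Conditions: MeNH(OMe)·HCl, AlMe3, CH2Cl2, 0 °C → rt; aq. potassium sodium tartrate
Reagents that add atoms: N,O-dimethylhydroxylamine hydrochloride, CNOC.Cl
Why: Aminolysis of the activated acetal-lactone by the aluminium amide (Weinreb amide formation) should open the dioxolanone chemoselectively, the hemiacetal collapsing to the tertiary alcohol and pivalaldehyde with C4 not involved.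

Step 7
Reactants: 12 (1S)-1-hydroxy-N,2-dimethoxy-N-methyl-4-oxocyclohex-2-ene-1-carboxamide
Product: 13 (1S)-N,1,2-trimethoxy-N-methyl-4-oxocyclohex-2-ene-1-carboxamide
Conditions: NaN(SiMe3)2 (1.05 equiv), THF, −78 °C; MeOTf (1.2 equiv), −78 → −40 °C; aq. NaHCO3
Reagents that add atoms: methyl trifluoromethanesulfonate, COS(=O)(=O)C(F)(F)F
Why: Kinetic deprotonation of the O–H and immediate O-alkylation of the alkoxide by the triflate at low temperature (Williamson ether synthesis) should methylate the hindered tertiary alcohol before proton transfer from the ring α′-CH2 can compete.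

Step 8
Reactants: 14 vanillin
Product: 15 3-methoxy-4-(triisopropylsilyloxy)benzaldehyde
Conditions: iPr3SiCl, imidazole, DMF, rt
Reagents that add atoms: chlorotri(propan-2-yl)silane, CC(C)[Si](Cl)(C(C)C)C(C)C
Why: Silylation of the phenol (silyl ether formation) with the bulky triisopropylsilyl group gives protection that should survive organomagnesium, amide-base and hydrogenation conditions and fall to fluoride at the end.

Step 9
Reactants: 15 3-methoxy-4-(triisopropylsilyloxy)benzaldehyde
Product: 16 [3-methoxy-4-(triisopropylsilyloxy)phenyl]methanol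
Conditions: NaBH4, MeOH, 0 °C
Reagents that add atoms: none
Why: Borohydride reduction of the aryl aldehyde gives the benzylic alcohol and leaves the aryl silyl ether intact.

Step 10
Reactants: 16 [3-methoxy-4-(triisopropylsilyloxy)phenyl]methanol
Product: 17 [4-(chloromethyl)-2-methoxyphenoxy]triisopropylsilane
Conditions: PPh3, NCS, CH2Cl2, 0 °C → rt
Reagents that add atoms: N-chlorosuccinimide, O=C1CCC(=O)N1Cl
Why: Appel-type chlorination under neutral conditions converts the benzylic alcohol into the chloride without acid that could cleave the silyl ether.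

Step 11
Reactants: 13 (1S)-N,1,2-trimethoxy-N-methyl-4-oxocyclohex-2-ene-1-carboxamide; 17 [4-(chloromethyl)-2-methoxyphenoxy]triisopropylsilane
Product: 19 (4S)-3,4-dimethoxy-4-{[3-methoxy-4-(triisopropylsilyloxy)phenyl]acetyl}cyclohex-2-en-1-one, via benzylmagnesium chloride 18 (not isolated)
Conditions: 17, Mg, THF, 0 °C; separately 13, LiN(SiMe3)2 (1.1 equiv), THF, −78 °C; then the Grignard solution (2.5 equiv), −78 → 0 °C; aq. NH4Cl
Reagents that add atoms: none
Why: Magnesium insertion gives the benzylic Grignard reagent, which should add once to the N-methoxy-N-methylamide through the stable magnesium chelate (Weinreb ketone synthesis), the ring ketone being masked during the addition as its lithium enolate and returned on quench.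

Step 12
Reactants: 19 (4S)-3,4-dimethoxy-4-{[3-methoxy-4-(triisopropylsilyloxy)phenyl]acetyl}cyclohex-2-en-1-one
Product: 20 (1Z)-1-[(1S)-1,2-dimethoxy-4-oxocyclohex-2-en-1-yl]-2-[3-methoxy-4-(triisopropylsilyloxy)phenyl]ethenyl trifluoromethanesulfonate
Conditions: KN(SiMe3)2 (1.05 equiv), THF, −78 °C; PhNTf2, −78 → 0 °C
Reagents that add atoms: N-phenylbis(trifluoromethanesulfonimide), O=S(=O)(N(c1ccccc1)S(=O)(=O)C(F)(F)F)C(F)(F)F
Why: The benzylic C8 protons are by far the most acidic, so one equivalent of base should enolise only the side-chain ketone, and the bulky quaternary substituent enforces the Z(O) enolate geometry that O-sulfonylation (enol triflate formation) preserves.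

Step 13
Reactants: 20 (1Z)-1-[(1S)-1,2-dimethoxy-4-oxocyclohex-2-en-1-yl]-2-[3-methoxy-4-(triisopropylsilyloxy)phenyl]ethenyl trifluoromethanesulfonate
Product: 21 (4R)-3,4-dimethoxy-4-{(1E)-1-[3-methoxy-4-(triisopropylsilyloxy)phenyl]prop-1-en-2-yl}cyclohex-2-en-1-one
Conditions: MeZnCl, Pd(PPh3)4 (5 mol %), THF, 50 °C
Reagents that add atoms: methylzinc chloride, C[Zn]Cl
Why: Negishi cross-coupling of the alkenyl triflate with the methylzinc reagent proceeds with retention of alkene geometry and tolerates the ring ketone, so the E trisubstituted styrene should result.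

Step 14
Reactants: 21 (4R)-3,4-dimethoxy-4-{(1E)-1-[3-methoxy-4-(triisopropylsilyloxy)phenyl]prop-1-en-2-yl}cyclohex-2-en-1-one
Product: 22 (4R)-3,4-dimethoxy-4-{(2R)-1-[3-methoxy-4-(triisopropylsilyloxy)phenyl]propan-2-yl}cyclohex-2-en-1-one
Conditions: H2 (50 bar), [Ir(cod)(L)][B(C6H3-3,5-(CF3)2)4] (2 mol %), L = (S)-4-tert-butyl-2-[2-(di-o-tolylphosphanyl)phenyl]-4,5-dihydro-1,3-oxazole, CH2Cl2, rt; stop at one equivalent of H2
Reagents that add atoms: none
Why: Catalyst-controlled asymmetric hydrogenation of the E trisubstituted aryl alkene by a cationic iridium phosphine–oxazoline complex should deliver H2 to the Si face of C7 and so set 7R (the S ligand is expected by analogy with E-1,2-diarylpropenes, its antipode being used should the face prove opposite), while the push–pull ring alkene and the ketone are poor substrates.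

Step 15
Reactants: 22 (4R)-3,4-dimethoxy-4-{(2R)-1-[3-methoxy-4-(triisopropylsilyloxy)phenyl]propan-2-yl}cyclohex-2-en-1-one
Product: 23 (4R,6RS)-6-allyl-3,4-dimethoxy-4-{(2R)-1-[3-methoxy-4-(triisopropylsilyloxy)phenyl]propan-2-yl}cyclohex-2-en-1-one
Conditions: LiN(iPr)2 (1.1 equiv), THF, −78 °C; allyl bromide, DMPU, −78 → −20 °C
Reagents that add atoms: allyl bromide, C=CCBr
Why: Kinetic deprotonation at the only enolisable position (C2, the α′ carbon of the vinylogous ester) and C-alkylation of the lithium enolate (Stork–Danheiser type alkylation) should install the allyl group, the new C2 centre forming as an inconsequential epimer mixture because it becomes sp2 in the next step.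

Step 16
Reactants: 23 (4R,6RS)-6-allyl-3,4-dimethoxy-4-{(2R)-1-[3-methoxy-4-(triisopropylsilyloxy)phenyl]propan-2-yl}cyclohex-2-en-1-one
Product: 26 (4S)-2-allyl-4,5-dimethoxy-4-{(2R)-1-[3-methoxy-4-(triisopropylsilyloxy)phenyl]propan-2-yl}cyclohexa-2,5-dien-1-one, via selenide 24 (not isolated), via selenoxide 25 (not isolated)
Conditions: LiN(iPr)2, THF, −78 °C; PhSeCl (1.0 equiv), −78 °C; then H2O2 (30%), pyridine, CH2Cl2, 0 °C → rt
Reagents that add atoms: none
Why: α-Selenenylation of the C2 enolate, oxidation and syn-elimination (selenoxide elimination) should introduce the C2–C3 double bond, the endocyclic ring-conjugated alkene being the usual outcome for 2-alkyl-2-selanyl cyclohexanones.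

Step 17
Reactants: 26 (4S)-2-allyl-4,5-dimethoxy-4-{(2R)-1-[3-methoxy-4-(triisopropylsilyloxy)phenyl]propan-2-yl}cyclohexa-2,5-dien-1-one
Product: 27 (4S)-4-[(2R)-1-(4-hydroxy-3-methoxyphenyl)propan-2-yl]-4,5-dimethoxy-2-(prop-2-en-1-yl)cyclohexa-2,5-dien-1-one
Conditions: Bu4NF, AcOH, THF, 0 °C
Reagents that add atoms: none
Why: Fluoride cleaves the aryl Si–O bond (desilylation) under acetic acid buffering, which keeps phenoxide from building up beside the acid- and base-sensitive cross-conjugated dienone.

Compound list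
1 | (R)-lactic acid | C[C@@H](O)C(=O)O | starting material
2 | pivalaldehyde | CC(C)(C)C=O | starting material
3 | (2R,5R)-2-tert-butyl-5-methyl-1,3-dioxolan-4-one (cis) | C[C@H]1O[C@@H](C(C)(C)C)OC1=O | intermediate
4 | (2S,5RS)-5-bromo-2-tert-butyl-5-methyl-1,3-dioxolan-4-one (acetal carbon unchanged in space; descriptor changes by priority only) | CC1(Br)O[C@@H](C(C)(C)C)OC1=O | intermediate (not isolated)
5 | (R)-2-tert-butyl-5-methylene-1,3-dioxolan-4-one | C=C1O[C@@H](C(C)(C)C)OC1=O | intermediate
6 | 1,1-dimethoxyethene | C=C(OC)OC | starting material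
7 | acetyl chloride | CC(=O)Cl | starting material
8 | 4,4-dimethoxybut-3-en-2-one | CC(=O)C=C(OC)OC | intermediate
9 | 1,1-dimethoxy-3-(trimethylsilyloxy)buta-1,3-diene | C=C(O[Si](C)(C)C)C=C(OC)OC | intermediate
10 | (2R,5S)-2-tert-butyl-6,6-dimethoxy-8-(trimethylsilyloxy)-1,3-dioxaspiro[4.5]dec-7-en-4-one | COC1(OC)C=C(O[Si](C)(C)C)CC[C@]12O[C@@H](C(C)(C)C)OC2=O | intermediate (not isolated)
11 | (2R,5S)-2-tert-butyl-6-methoxy-1,3-dioxaspiro[4.5]dec-6-ene-4,8-dione | COC1=CC(=O)CC[C@]12O[C@@H](C(C)(C)C)OC2=O | intermediate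
12 | (1S)-1-hydroxy-N,2-dimethoxy-N-methyl-4-oxocyclohex-2-ene-1-carboxamide | COC1=CC(=O)CC[C@@]1(O)C(=O)N(C)OC | intermediate
13 | (1S)-N,1,2-trimethoxy-N-methyl-4-oxocyclohex-2-ene-1-carboxamide | COC1=CC(=O)CC[C@@]1(OC)C(=O)N(C)OC | intermediate
14 | vanillin | COc1cc(C=O)ccc1O | starting material
15 | 3-methoxy-4-(triisopropylsilyloxy)benzaldehyde | COc1cc(C=O)ccc1O[Si](C(C)C)(C(C)C)C(C)C | intermediate
16 | [3-methoxy-4-(triisopropylsilyloxy)phenyl]methanol | COc1cc(CO)ccc1O[Si](C(C)C)(C(C)C)C(C)C | intermediate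
17 | [4-(chloromethyl)-2-methoxyphenoxy]triisopropylsilane | COc1cc(CCl)ccc1O[Si](C(C)C)(C(C)C)C(C)C | intermediate
18 | [3-methoxy-4-(triisopropylsilyloxy)benzyl]magnesium chloride | COc1cc(C[Mg]Cl)ccc1O[Si](C(C)C)(C(C)C)C(C)C | intermediate (not isolated)
19 | (4S)-3,4-dimethoxy-4-{[3-methoxy-4-(triisopropylsilyloxy)phenyl]acetyl}cyclohex-2-en-1-one | COC1=CC(=O)CC[C@@]1(OC)C(=O)Cc1ccc(O[Si](C(C)C)(C(C)C)C(C)C)c(OC)c1 | intermediate
20 | (1Z)-1-[(1S)-1,2-dimethoxy-4-oxocyclohex-2-en-1-yl]-2-[3-methoxy-4-(triisopropylsilyloxy)phenyl]ethenyl trifluoromethanesulfonate | COC1=CC(=O)CC[C@@]1(OC)/C(OS(=O)(=O)C(F)(F)F)=C/c1ccc(O[Si](C(C)C)(C(C)C)C(C)C)c(OC)c1 | intermediate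
21 | (4R)-3,4-dimethoxy-4-{(1E)-1-[3-methoxy-4-(triisopropylsilyloxy)phenyl]prop-1-en-2-yl}cyclohex-2-en-1-one | COC1=CC(=O)CC[C@@]1(OC)/C(C)=C/c1ccc(O[Si](C(C)C)(C(C)C)C(C)C)c(OC)c1 | intermediate
22 | (4R)-3,4-dimethoxy-4-{(2R)-1-[3-methoxy-4-(triisopropylsilyloxy)phenyl]propan-2-yl}cyclohex-2-en-1-one | COC1=CC(=O)CC[C@@]1(OC)[C@H](C)Cc1ccc(O[Si](C(C)C)(C(C)C)C(C)C)c(OC)c1 | intermediate
23 | (4R,6RS)-6-allyl-3,4-dimethoxy-4-{(2R)-1-[3-methoxy-4-(triisopropylsilyloxy)phenyl]propan-2-yl}cyclohex-2-en-1-one | COC1=CC(=O)C(CC=C)C[C@@]1(OC)[C@H](C)Cc1ccc(O[Si](C(C)C)(C(C)C)C(C)C)c(OC)c1 | intermediate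
24 | (4R,6RS)-6-allyl-3,4-dimethoxy-4-{(2R)-1-[3-methoxy-4-(triisopropylsilyloxy)phenyl]propan-2-yl}-6-(phenylselanyl)cyclohex-2-en-1-one | COC1=CC(=O)C(CC=C)([Se]c2ccccc2)C[C@@]1(OC)[C@H](C)Cc1ccc(O[Si](C(C)C)(C(C)C)C(C)C)c(OC)c1 | intermediate (not isolated)
25 | Se-oxide of 24, the 6-(phenylseleninyl) ketone | COC1=CC(=O)C(CC=C)([Se](=O)c2ccccc2)C[C@@]1(OC)[C@H](C)Cc1ccc(O[Si](C(C)C)(C(C)C)C(C)C)c(OC)c1 | intermediate (not isolated)
26 | (4S)-2-allyl-4,5-dimethoxy-4-{(2R)-1-[3-methoxy-4-(triisopropylsilyloxy)phenyl]propan-2-yl}cyclohexa-2,5-dien-1-one | C=CCC1=C[C@@](OC)([C@H](C)Cc2ccc(O[Si](C(C)C)(C(C)C)C(C)C)c(OC)c2)C(OC)=CC1=O | intermediate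
27 | (4S)-4-[(2R)-1-(4-hydroxy-3-methoxyphenyl)propan-2-yl]-4,5-dimethoxy-2-(prop-2-en-1-yl)cyclohexa-2,5-dien-1-one | C=CCC1=C[C@@](OC)([C@H](C)Cc2ccc(O)c(OC)c2)C(OC)=CC1=O | target

Total step count: 17.
Longest linear sequence: 12 steps (steps 1, 2, 5, 6, 7, 11, 12, 13, 14, 15, 16, 17, from (R)-lactic acid).

Steps most likely to fail

Step 14. The hindered trisubstituted alkene may turn over slowly, the catalyst may fail to override the facial bias imposed by C4, and the ring alkene may start to be reduced if the reaction is forced. The fallback sets out from 13 and comes back at 22. With its ring ketone masked as the lithium enolate (LiN(SiMe3)2), 13 is treated with MeMgBr to give the methyl ketone (4S)-4-acetyl-3,4-dimethoxycyclohex-2-en-1-one F1. Wittig methylenation (Ph3P=CH2) gives (4R)-3,4-dimethoxy-4-(prop-1-en-2-yl)cyclohex-2-en-1-one F2. Hydroboration with 9-borabicyclo[3.3.1]nonane, which should hydroborate the 1,1-disubstituted alkene faster than it reduces the deactivated ring carbonyl, gives 9-{(2R)-2-[(1R)-1,2-dimethoxy-4-oxocyclohex-2-en-1-yl]propyl}-9-borabicyclo[3.3.1]nonane F3. Suzuki–Miyaura coupling of F3 (Pd(dppf)Cl2, K3PO4) with (4-bromo-2-methoxyphenoxy)triisopropylsilane F4, made from 4-bromo-2-methoxyphenol and iPr3SiCl, gives 22. C7 is then set by substrate-controlled hydroboration, and because C7 epimers are diastereomers they can be separated by chromatography.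

Step 16. Syn-elimination of the selenoxide may go toward the allylic CH2 to give an exocyclic diene instead of toward C3–H, and the selenium electrophile may add to the terminal alkene. The fallback sets out from 22 and comes back at 26; it installs the unsaturation before the allyl group. Selenenylation of the enolate of 22 (LiN(iPr)2, PhSeCl) gives (4R,6RS)-3,4-dimethoxy-4-{(2R)-1-[3-methoxy-4-(triisopropylsilyloxy)phenyl]propan-2-yl}-6-(phenylselanyl)cyclohex-2-en-1-one F5. Bromination of its enolate (NBS) gives the 6-bromo-6-(phenylselanyl) ketone F6, and oxidation (H2O2) gives the selenoxide F7. This can eliminate only toward C3–H and should give (4S)-2-bromo-4,5-dimethoxy-4-{(2R)-1-[3-methoxy-4-(triisopropylsilyloxy)phenyl]propan-2-yl}cyclohexa-2,5-dien-1-one F8. Stille coupling of F8 with allyltributylstannane (Pd(PPh3)4) gives 26.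

Step 5. The diene may hydrolyse or the dienophile polymerise before they combine, and facial control may be incomplete at the temperature needed for conversion. The fallback sets out from 8 and 5 and comes back at 11; it makes the same two bonds stepwise by a Michael–Michael annulation. The lithium dienolate of 8 (LiN(iPr)2, THF, −78 °C) adds to the methylene of 5 to give the open-chain adduct (2R)-2-tert-butyl-5-(5,5-dimethoxy-3-oxopent-4-en-1-yl)-1,3-dioxolan-4-one F9 as its lactone enolate. This enolate attacks the ketene-acetal carbon anti to tert-butyl, the usual sense for alkylation of such acetal enolates, and loses methoxide to give 11.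

Further compounds
F1 | step 14 | (4S)-4-acetyl-3,4-dimethoxycyclohex-2-en-1-one | COC1=CC(=O)CC[C@@]1(OC)C(C)=O
F2 | step 14 | (4R)-3,4-dimethoxy-4-(prop-1-en-2-yl)cyclohex-2-en-1-one | COC1=CC(=O)CC[C@@]1(OC)C(C)=C
F3 | step 14 | 9-{(2R)-2-[(1R)-1,2-dimethoxy-4-oxocyclohex-2-en-1-yl]propyl}-9-borabicyclo[3.3.1]nonane | COC1=CC(=O)CC[C@@]1(OC)[C@H](C)CB1C2CCCC1CCC2
F4 | step 14 | (4-bromo-2-methoxyphenoxy)triisopropylsilane | COc1cc(Br)ccc1O[Si](C(C)C)(C(C)C)C(C)C
F5 | step 16 | (4R,6RS)-3,4-dimethoxy-4-{(2R)-1-[3-methoxy-4-(triisopropylsilyloxy)phenyl]propan-2-yl}-6-(phenylselanyl)cyclohex-2-en-1-one | COC1=CC(=O)C([Se]c2ccccc2)C[C@@]1(OC)[C@H](C)Cc1ccc(O[Si](C(C)C)(C(C)C)C(C)C)c(OC)c1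
F6 | step 16 | (4R,6RS)-6-bromo-3,4-dimethoxy-4-{(2R)-1-[3-methoxy-4-(triisopropylsilyloxy)phenyl]propan-2-yl}-6-(phenylselanyl)cyclohex-2-en-1-one | COC1=CC(=O)C(Br)([Se]c2ccccc2)C[C@@]1(OC)[C@H](C)Cc1ccc(O[Si](C(C)C)(C(C)C)C(C)C)c(OC)c1
F7 | step 16 | Se-oxide of F6, the 6-bromo-6-(phenylseleninyl) ketone | COC1=CC(=O)C(Br)([Se](=O)c2ccccc2)C[C@@]1(OC)[C@H](C)Cc1ccc(O[Si](C(C)C)(C(C)C)C(C)C)c(OC)c1
F8 | step 16 | (4S)-2-bromo-4,5-dimethoxy-4-{(2R)-1-[3-methoxy-4-(triisopropylsilyloxy)phenyl]propan-2-yl}cyclohexa-2,5-dien-1-one | COC1=CC(=O)C(Br)=C[C@@]1(OC)[C@H](C)Cc1ccc(O[Si](C(C)C)(C(C)C)C(C)C)c(OC)c1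
F9 | step 5 | (2R)-2-tert-butyl-5-(5,5-dimethoxy-3-oxopent-4-en-1-yl)-1,3-dioxolan-4-one | COC(OC)=CC(=O)CCC1O[C@@H](C(C)(C)C)OC1=O
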